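**Retrosynthetic overview**
1. Target ⇐ acetylation of the C17 alcohol; the C13–C14 CH2–CH2 link ⇐ diimide reduction of the alkene from a macrocyclic ring-closing metathesis of two vinyl groups (14-membered ring, closed last).
2. 2,5-Dihydrofuran with its tetrasubstituted C1=C15 alkene and a vinyl handle at C1 ⇐ ring-closing enyne metathesis of a propargyl 2-(silyloxymethyl)allyl ether (five-membered ring, closed second).
3. That ether ⇐ Williamson coupling of the C2 alkynol with an allylic bromide from 2-methylenepropane-1,3-diol; C2–OH ⇐ ethynyl addition to an enal, then lipase acylation of the 2S epimer only.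
4. 7,8-Epoxide (closed first, first stereocentres) ⇐ catalytic asymmetric Shi epoxidation of the central alkene of a farnesyl diester whose two other alkenes are deactivated by allylic acyloxy groups.
5. C2–C13 chain with its (E)-alkenes ⇐ (2E,6E)-farnesol after SeO2 oxidation of the terminal (E)-methyl.

Assumption: atom labels C1–C17 in the Why lines are the cembrane numbers of the target (ring C1–C14, O–CH = C2, epoxide = C7/C8, ring-fusion alkene = C1=C15, ring OCH2 = C16, CH2OAc = C17); the L-fructose-derived Shi ketone is a purchased catalyst.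

**Route**

Step 1
Reactants: 1 (2E,6E)-farnesol
Product: 2 (2E,6E)-farnesyl acetate
Conditions: Ac2O, pyridine, DMAP (cat.), CH2Cl2, 0 °C to rt
Reagents that add atoms: acetic anhydride, CC(=O)OC(C)=O
Why: DMAP-catalysed esterification of the primary allylic alcohol gives an acetate that deactivates the C3=C4 alkene towards electrophilic oxidants and can later be cleaved beside a pivalate.

Step 2
Reactants: 2 (2E,6E)-farnesyl acetate
Product: 3 (2E,6E,10E)-12-hydroxy-3,7,11-trimethyldodeca-2,6,10-trien-1-yl acetate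
Conditions: SeO2 (0.3 equiv), t-BuOOH (3 equiv), salicylic acid (cat.), CH2Cl2, rt
Reagents that add atoms: tert-butyl hydroperoxide, CC(C)(C)OO (its oxygen is passed on through catalytic SeO2, O=[Se]=O)
Why: Sharpless–Umbreit allylic oxidation (ene reaction, then [2,3]-sigmatropic shift) attacks the (E)-methyl of the terminal, least hindered trisubstituted alkene and gives the (E)-allylic alcohol that becomes C13.

Step 3
Reactants: 3 (2E,6E,10E)-12-hydroxy-3,7,11-trimethyldodeca-2,6,10-trien-1-yl acetate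
Product: 4 (2E,6E,10E)-3,7,11-trimethyl-12-(pivaloyloxy)dodeca-2,6,10-trien-1-yl acetate
Conditions: t-BuCOCl, pyridine, DMAP (cat.), CH2Cl2, 0 °C
Reagents that add atoms: pivaloyl chloride, CC(C)(C)C(=O)Cl
Why: Acylation gives a hindered ester that makes the C11=C12 alkene electron-poor and survives the later base-catalysed methanolyses.

Step 4
Reactants: 4 (2E,6E,10E)-3,7,11-trimethyl-12-(pivaloyloxy)dodeca-2,6,10-trien-1-yl acetate
Product: 5 (2E,6S,7S,10E)-6,7-epoxy-3,7,11-trimethyl-12-(pivaloyloxy)dodeca-2,10-dien-1-yl acetate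
Conditions: L-fructose-derived Shi ketone (1,2:4,5-di-O-isopropylidene-β-L-erythro-2,3-hexodiulo-2,6-pyranose, 0.3 equiv), KHSO5 (as 2KHSO5·KHSO4·K2SO4), K2CO3, Bu4NHSO4, Na2B4O7 buffer pH 10.5, MeCN–(MeO)2CH2–H2O, 0 °C
Reagents that add atoms: potassium peroxymonosulfate, [K+].[O-]S(=O)(=O)OO
Why: In this Shi asymmetric epoxidation the chiral dioxirane attacks only the central trialkyl alkene, because both flanking alkenes carry allylic acyloxy groups, and the L-fructose-derived catalyst delivers oxygen through the spiro transition state to the face that gives the (6S,7S) epoxide, which is C7/C8 of the target.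

Step 5
Reactants: 5 (2E,6S,7S,10E)-6,7-epoxy-3,7,11-trimethyl-12-(pivaloyloxy)dodeca-2,10-dien-1-yl acetate
Product: 6 (2E,6S,7S,10E)-6,7-epoxy-1-hydroxy-3,7,11-trimethyldodeca-2,10-dien-12-yl pivalate
Conditions: K2CO3 (0.3 equiv), MeOH, 0 °C
Reagents that add atoms: none
Why: Base-catalysed transesterification (Zemplén-type methanolysis) removes the unhindered acetate far faster than the pivalate and leaves the trisubstituted epoxide untouched.

Step 6
Reactants: 6 (2E,6S,7S,10E)-6,7-epoxy-1-hydroxy-3,7,11-trimethyldodeca-2,10-dien-12-yl pivalate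
Product: 7 (2E,6S,7S,10E)-6,7-epoxy-3,7,11-trimethyl-1-oxododeca-2,10-dien-12-yl pivalate
Conditions: MnO2 (excess), CH2Cl2, rt
Reagents that add atoms: none
Why: MnO2 allylic oxidation converts the primary allylic alcohol into the (E)-enal without over-oxidation and without touching the epoxide or the ester.

Step 7
Reactants: 7 (2E,6S,7S,10E)-6,7-epoxy-3,7,11-trimethyl-1-oxododeca-2,10-dien-12-yl pivalate
Product: 8 (4E,8S,9S,12E)-8,9-epoxy-3-hydroxy-5,9,13-trimethyltetradeca-4,12-dien-1-yn-14-yl pivalate, 1:1 mixture of 3R and 3S epimers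
Conditions: HC≡CMgBr (1.5 equiv), THF, −78 °C; aq. NH4Cl
Reagents that add atoms: ethynylmagnesium bromide, C#C[Mg]Br
Why: 1,2-Addition of the alkynyl Grignard reagent to the β,β-disubstituted enal at low temperature builds the C1–C2 bond and gives both C2 epimers, since the remote epoxide exerts no control and the hindered pivalate does not react.

Step 8
Reactants: 8 (4E,8S,9S,12E)-8,9-epoxy-3-hydroxy-5,9,13-trimethyltetradeca-4,12-dien-1-yn-14-yl pivalate, 1:1 mixture of 3R and 3S epimers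
Product: 9 (3S,4E,8S,9S,12E)-3-acetoxy-8,9-epoxy-5,9,13-trimethyltetradeca-4,12-dien-1-yn-14-yl pivalate
Conditions: lipase (Burkholderia cepacia lipase, immobilised), vinyl acetate (5 equiv), t-BuOMe, 30 °C, stopped near 50% conversion
Reagents that add atoms: vinyl acetate, C=COC(C)=O
Why: In this lipase-catalysed kinetic resolution by irreversible transesterification, Kazlauskas' rule (slim ethynyl in the medium pocket, branched alkenyl chain in the large pocket) predicts that the serine hydrolase acylates only the 3S alcohol, which fixes C2 of the target, while the 3R half of 8 stays as the alcohol and is removed by chromatography.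

Step 9
Reactants: 9 (3S,4E,8S,9S,12E)-3-acetoxy-8,9-epoxy-5,9,13-trimethyltetradeca-4,12-dien-1-yn-14-yl pivalate
Product: 10 (3S,4E,8S,9S,12E)-8,9-epoxy-3-hydroxy-5,9,13-trimethyltetradeca-4,12-dien-1-yn-14-yl pivalate
Conditions: K2CO3 (0.3 equiv), MeOH, 0 °C
Reagents that add atoms: none
Why: Base-catalysed methanolysis cleaves the propargylic acetate at the acyl carbon, so the C2 configuration is retained, and again spares the pivalate.

Step 10
Reactants: 11 2-methylenepropane-1,3-diol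
Product: 12 2-{[tert-butyl(dimethyl)silyl]oxymethyl}prop-2-en-1-ol
Conditions: NaH (1.0 equiv), THF, 0 °C; then t-BuMe2SiCl (1.0 equiv)
Reagents that add atoms: tert-butyldimethylsilyl chloride, CC(C)(C)[Si](C)(C)Cl
Why: Monosilylation of the symmetric diol through its poorly soluble monosodium alkoxide (McDougal protocol) gives the mono-ether cleanly; no stereocentre is involved.

Step 11
Reactants: 12 2-{[tert-butyl(dimethyl)silyl]oxymethyl}prop-2-en-1-ol
Product: 13 {[2-(bromomethyl)prop-2-en-1-yl]oxy}(tert-butyl)dimethylsilane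
Conditions: CBr4, PPh3, CH2Cl2, 0 °C
Reagents that add atoms: carbon tetrabromide, BrC(Br)(Br)Br
Why: The Appel reaction converts the primary allylic alcohol into the bromide under neutral conditions that keep the silyl ether.

Step 12
Reactants: 10 (3S,4E,8S,9S,12E)-8,9-epoxy-3-hydroxy-5,9,13-trimethyltetradeca-4,12-dien-1-yn-14-yl pivalate; 13 {[2-(bromomethyl)prop-2-en-1-yl]oxy}(tert-butyl)dimethylsilane
Product: 14 (3S,4E,8S,9S,12E)-3-[(2-{[tert-butyl(dimethyl)silyl]oxymethyl}prop-2-en-1-yl)oxy]-8,9-epoxy-5,9,13-trimethyltetradeca-4,12-dien-1-yn-14-yl pivalate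
Conditions: NaH (1.1 equiv), THF, 0 °C; then 13, 0 °C to rt
Reagents that add atoms: none
Why: In this Williamson ether synthesis the sodium alkoxide of 10 displaces the reactive allylic bromide by SN2 at the primary carbon, so the C2–O bond and its configuration are untouched.

Step 13
Reactants: 14 (3S,4E,8S,9S,12E)-3-[(2-{[tert-butyl(dimethyl)silyl]oxymethyl}prop-2-en-1-yl)oxy]-8,9-epoxy-5,9,13-trimethyltetradeca-4,12-dien-1-yn-14-yl pivalate
Product: 15 (2S)-4-{[tert-butyl(dimethyl)silyl]oxymethyl}-3-ethenyl-2-[(1E,5S,6S,9E)-5,6-epoxy-2,6,10-trimethyl-11-(pivaloyloxy)undeca-1,9-dien-1-yl]-2,5-dihydrofuran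
Conditions: second-generation Grubbs catalyst RuCl2(=CHPh)(PCy3)(1,3-dimesitylimidazolidin-2-ylidene) (10 mol%), toluene (0.01 M), 80 °C
Reagents that add atoms: none
Why: In this ring-closing enyne metathesis (exo mode) the ruthenium carbene adds to the terminal alkyne and the resulting vinyl carbene closes onto the 1,1-disubstituted alkene, which forms the five-membered ring with its tetrasubstituted C1=C15 alkene and leaves a vinyl group on C1 without involving C2.

Step 14
Reactants: 15 (2S)-4-{[tert-butyl(dimethyl)silyl]oxymethyl}-3-ethenyl-2-[(1E,5S,6S,9E)-5,6-epoxy-2,6,10-trimethyl-11-(pivaloyloxy)undeca-1,9-dien-1-yl]-2,5-dihydrofuran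
Product: 16 (2S)-4-{[tert-butyl(dimethyl)silyl]oxymethyl}-3-ethenyl-2-[(1E,5S,6S,9E)-5,6-epoxy-11-hydroxy-2,6,10-trimethylundeca-1,9-dien-1-yl]-2,5-dihydrofuran
Conditions: i-Bu2AlH (2.5 equiv), CH2Cl2, −78 °C; aq. potassium sodium tartrate
Reagents that add atoms: none
Why: Reductive cleavage of the pivalate ester by i-Bu2AlH at −78 °C frees the C13 alcohol while the epoxide, the silyl ether and the allylic ethers are inert at this temperature.

Step 15
Reactants: 16 (2S)-4-{[tert-butyl(dimethyl)silyl]oxymethyl}-3-ethenyl-2-[(1E,5S,6S,9E)-5,6-epoxy-11-hydroxy-2,6,10-trimethylundeca-1,9-dien-1-yl]-2,5-dihydrofuran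
Product: 17 (2S)-4-{[tert-butyl(dimethyl)silyl]oxymethyl}-3-ethenyl-2-[(1E,5S,6S,9E)-5,6-epoxy-2,6,10-trimethyl-11-oxoundeca-1,9-dien-1-yl]-2,5-dihydrofuran
Conditions: Dess–Martin periodinane, NaHCO3, CH2Cl2, 0 °C
Reagents that add atoms: none
Why: Buffered Dess–Martin oxidation gives the (E)-enal under non-acidic conditions that spare the epoxide and, unlike MnO2, carry no risk of dehydrogenating the dihydrofuran to a furan.

Step 16
Reactants: 17 (2S)-4-{[tert-butyl(dimethyl)silyl]oxymethyl}-3-ethenyl-2-[(1E,5S,6S,9E)-5,6-epoxy-2,6,10-trimethyl-11-oxoundeca-1,9-dien-1-yl]-2,5-dihydrofuran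
Product: 18 (2S)-4-{[tert-butyl(dimethyl)silyl]oxymethyl}-3-ethenyl-2-[(1E,5S,6S,9E)-5,6-epoxy-2,6,10-trimethyldodeca-1,9,11-trien-1-yl]-2,5-dihydrofuran
Conditions: Ph3PCH3Br, KN(SiMe3)2, THF, −78 to 0 °C
Reagents that add atoms: methyltriphenylphosphonium bromide, C[P+](c1ccccc1)(c1ccccc1)c1ccccc1.[Br-]
Why: Wittig methylenation of the enal with the non-stabilised ylide gives the terminal diene and keeps the (E)-geometry of C11=C12.

Step 17
Reactants: 18 (2S)-4-{[tert-butyl(dimethyl)silyl]oxymethyl}-3-ethenyl-2-[(1E,5S,6S,9E)-5,6-epoxy-2,6,10-trimethyldodeca-1,9,11-trien-1-yl]-2,5-dihydrofuran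
Product: 19 (2S,7S,8S,3E,11E)-17-{[tert-butyl(dimethyl)silyl]oxy}-2,16:7,8-diepoxycembra-1(15),3,11,13-tetraene (C13=C14 as E/Z mixture)
Conditions: second-generation Grubbs catalyst RuCl2(=CHPh)(PCy3)(1,3-dimesitylimidazolidin-2-ylidene) (15 mol%), CH2Cl2 (1 mM), 40 °C
Reagents that add atoms: none
Why: Ring-closing metathesis of the two monosubstituted vinyl termini under high dilution closes the 14-membered ring with loss of ethylene, the tri- and tetrasubstituted alkenes being too hindered to take part and the E/Z ratio of the new alkene being irrelevant.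

Step 18
Reactants: 19 (2S,7S,8S,3E,11E)-17-{[tert-butyl(dimethyl)silyl]oxy}-2,16:7,8-diepoxycembra-1(15),3,11,13-tetraene
Product: 20 (2S,7S,8S,3E,11E)-17-{[tert-butyl(dimethyl)silyl]oxy}-2,16:7,8-diepoxycembra-1(15),3,11-triene
Conditions: 2-nitrobenzenesulfonylhydrazide, Et3N, CH2Cl2, rt
Reagents that add atoms: none
Why: Diimide reduction (concerted syn transfer of H2 from HN=NH made in situ) saturates the only 1,2-disubstituted alkene, since tri- and tetrasubstituted alkenes react far more slowly and the epoxide and allylic C–O bonds are inert to diimide.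

Step 19
Reactants: 20 (2S,7S,8S,3E,11E)-17-{[tert-butyl(dimethyl)silyl]oxy}-2,16:7,8-diepoxycembra-1(15),3,11-triene
Product: 21 (2S,7S,8S,3E,11E)-2,16:7,8-diepoxycembra-1(15),3,11-trien-17-ol
Conditions: Bu4NF, THF, 0 °C
Reagents that add atoms: none
Why: Fluoride-mediated desilylation frees the primary C17 alcohol under conditions harmless to the epoxide and the bis-allylic ether.

Step 20
Reactants: 21 (2S,7S,8S,3E,11E)-2,16:7,8-diepoxycembra-1(15),3,11-trien-17-ol
Product: 22 (2S,7S,8S,3E,11E)-17-acetoxy-2,16:7,8-diepoxycembra-1(15),3,11-triene (CNP0140293.1)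
Conditions: Ac2O, pyridine, DMAP (cat.), CH2Cl2, 0 °C
Reagents that add atoms: acetic anhydride, CC(=O)OC(C)=O
Why: DMAP-catalysed esterification of the primary allylic alcohol gives the target without touching the stereocentres set in steps 4 and 8.

**Compound list**
1 | (2E,6E)-farnesol, (2E,6E)-3,7,11-trimethyldodeca-2,6,10-trien-1-ol | CC(C)=CCC/C(C)=C/CC/C(C)=C/CO | starting material
2 | (2E,6E)-farnesyl acetate | CC(C)=CCC/C(C)=C/CC/C(C)=C/COC(C)=O | intermediate
3 | (2E,6E,10E)-12-hydroxy-3,7,11-trimethyldodeca-2,6,10-trien-1-yl acetate | OC/C(C)=C/CC/C(C)=C/CC/C(C)=C/COC(C)=O | intermediate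
4 | (2E,6E,10E)-3,7,11-trimethyl-12-(pivaloyloxy)dodeca-2,6,10-trien-1-yl acetate | CC(C)(C)C(=O)OC/C(C)=C/CC/C(C)=C/CC/C(C)=C/COC(C)=O | intermediate
5 | (2E,6S,7S,10E)-6,7-epoxy-3,7,11-trimethyl-12-(pivaloyloxy)dodeca-2,10-dien-1-yl acetate | CC(C)(C)C(=O)OC/C(C)=C/CC[C@]1(C)O[C@H]1CC/C(C)=C/COC(C)=O | intermediate
6 | (2E,6S,7S,10E)-6,7-epoxy-1-hydroxy-3,7,11-trimethyldodeca-2,10-dien-12-yl pivalate | CC(C)(C)C(=O)OC/C(C)=C/CC[C@]1(C)O[C@H]1CC/C(C)=C/CO | intermediate
7 | (2E,6S,7S,10E)-6,7-epoxy-3,7,11-trimethyl-1-oxododeca-2,10-dien-12-yl pivalate | CC(C)(C)C(=O)OC/C(C)=C/CC[C@]1(C)O[C@H]1CC/C(C)=C/C=O | intermediate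
8 | (4E,8S,9S,12E)-8,9-epoxy-3-hydroxy-5,9,13-trimethyltetradeca-4,12-dien-1-yn-14-yl pivalate, 1:1 mixture of 3R and 3S epimers | CC(C)(C)C(=O)OC/C(C)=C/CC[C@]1(C)O[C@H]1CC/C(C)=C/C(O)C#C | intermediate
9 | (3S,4E,8S,9S,12E)-3-acetoxy-8,9-epoxy-5,9,13-trimethyltetradeca-4,12-dien-1-yn-14-yl pivalate | CC(C)(C)C(=O)OC/C(C)=C/CC[C@]1(C)O[C@H]1CC/C(C)=C/[C@H](OC(C)=O)C#C | intermediate
10 | (3S,4E,8S,9S,12E)-8,9-epoxy-3-hydroxy-5,9,13-trimethyltetradeca-4,12-dien-1-yn-14-yl pivalate | CC(C)(C)C(=O)OC/C(C)=C/CC[C@]1(C)O[C@H]1CC/C(C)=C/[C@H](O)C#C | intermediate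
11 | 2-methylenepropane-1,3-diol | C=C(CO)CO | starting material
12 | 2-{[tert-butyl(dimethyl)silyl]oxymethyl}prop-2-en-1-ol | C=C(CO)CO[Si](C)(C)C(C)(C)C | intermediate
13 | {[2-(bromomethyl)prop-2-en-1-yl]oxy}(tert-butyl)dimethylsilane | C=C(CBr)CO[Si](C)(C)C(C)(C)C | intermediate
14 | (3S,4E,8S,9S,12E)-3-[(2-{[tert-butyl(dimethyl)silyl]oxymethyl}prop-2-en-1-yl)oxy]-8,9-epoxy-5,9,13-trimethyltetradeca-4,12-dien-1-yn-14-yl pivalate | CC(C)(C)C(=O)OC/C(C)=C/CC[C@]1(C)O[C@H]1CC/C(C)=C/[C@H](OCC(=C)CO[Si](C)(C)C(C)(C)C)C#C | intermediate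
15 | (2S)-4-{[tert-butyl(dimethyl)silyl]oxymethyl}-3-ethenyl-2-[(1E,5S,6S,9E)-5,6-epoxy-2,6,10-trimethyl-11-(pivaloyloxy)undeca-1,9-dien-1-yl]-2,5-dihydrofuran | CC(C)(C)C(=O)OC/C(C)=C/CC[C@]1(C)O[C@H]1CC/C(C)=C/[C@@H]1OCC(CO[Si](C)(C)C(C)(C)C)=C1C=C | intermediate
16 | (2S)-4-{[tert-butyl(dimethyl)silyl]oxymethyl}-3-ethenyl-2-[(1E,5S,6S,9E)-5,6-epoxy-11-hydroxy-2,6,10-trimethylundeca-1,9-dien-1-yl]-2,5-dihydrofuran | OC/C(C)=C/CC[C@]1(C)O[C@H]1CC/C(C)=C/[C@@H]1OCC(CO[Si](C)(C)C(C)(C)C)=C1C=C | intermediate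
17 | (2S)-4-{[tert-butyl(dimethyl)silyl]oxymethyl}-3-ethenyl-2-[(1E,5S,6S,9E)-5,6-epoxy-2,6,10-trimethyl-11-oxoundeca-1,9-dien-1-yl]-2,5-dihydrofuran | O=C/C(C)=C/CC[C@]1(C)O[C@H]1CC/C(C)=C/[C@@H]1OCC(CO[Si](C)(C)C(C)(C)C)=C1C=C | intermediate
18 | (2S)-4-{[tert-butyl(dimethyl)silyl]oxymethyl}-3-ethenyl-2-[(1E,5S,6S,9E)-5,6-epoxy-2,6,10-trimethyldodeca-1,9,11-trien-1-yl]-2,5-dihydrofuran | C=C/C(C)=C/CC[C@]1(C)O[C@H]1CC/C(C)=C/[C@@H]1OCC(CO[Si](C)(C)C(C)(C)C)=C1C=C | intermediate
19 | (2S,7S,8S,3E,11E)-17-{[tert-butyl(dimethyl)silyl]oxy}-2,16:7,8-diepoxycembra-1(15),3,11,13-tetraene, C13=C14 as E/Z mixture | CC(C)(C)[Si](C)(C)OCC1=C2C=C/C(C)=C/CC[C@]3(C)O[C@H]3CC/C(C)=C/[C@@H]2OC1 | intermediate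
20 | (2S,7S,8S,3E,11E)-17-{[tert-butyl(dimethyl)silyl]oxy}-2,16:7,8-diepoxycembra-1(15),3,11-triene | CC(C)(C)[Si](C)(C)OCC1=C2CC/C(C)=C/CC[C@]3(C)O[C@H]3CC/C(C)=C/[C@@H]2OC1 | intermediate
21 | (2S,7S,8S,3E,11E)-2,16:7,8-diepoxycembra-1(15),3,11-trien-17-ol | OCC1=C2CC/C(C)=C/CC[C@]3(C)O[C@H]3CC/C(C)=C/[C@@H]2OC1 | intermediate
22 | (2S,7S,8S,3E,11E)-17-acetoxy-2,16:7,8-diepoxycembra-1(15),3,11-triene (CNP0140293.1) | CC(=O)OCC1=C2CC/C(C)=C/CC[C@]3(C)O[C@H]3CC/C(C)=C/[C@@H]2OC1 | target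

**Step count and risks**

Total step count: 20. Longest linear sequence: 18 steps (steps 1–9, then 12–20, from farnesol); steps 10–11 prepare bromide 13.

The three steps most likely to fail:

Step 8, lipase resolution. Both groups on the carbinol carbon are unsaturated, so the selectivity between the C3 epimers of 8 could be too low, and at best half of the material is used. The fallback sets C2 by catalytic asymmetric alkynylation instead of resolution; it sets out from 7 and comes back at 10. Enal 7 is treated with trimethylsilylacetylene, Me2Zn and the ProPhenol ligand enantiomer that exposes the aldehyde face leading to the 3S carbinol (toluene, 4 °C). This gives (3S,4E,8S,9S,12E)-8,9-epoxy-3-hydroxy-5,9,13-trimethyl-1-(trimethylsilyl)tetradeca-4,12-dien-1-yn-14-yl pivalate F1. K2CO3 in MeOH at 0 °C then removes the C-silyl group and the route is rejoined at 10.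

Step 13, enyne ring closure. Closing a vinyl carbene onto a 1,1-disubstituted alkene to give a tetrasubstituted ring alkene is slow and may lose out to alkyne oligomerisation. The fallback separates the alkyne event from the ring closure; it sets out from 14 and comes back at 15. Cross enyne metathesis of 14 with ethylene (1 atm, RuCl2(=CHPh)(PCy3)(1,3-dimesitylimidazolidin-2-ylidene), CH2Cl2, rt) turns the alkyne into a 2-substituted buta-1,3-diene. The product is (4S,5E,9S,10S,13E)-4-[(2-{[tert-butyl(dimethyl)silyl]oxymethyl}prop-2-en-1-yl)oxy]-9,10-epoxy-6,10,14-trimethyl-3-methylidenepentadeca-1,5,13-trien-15-yl pivalate F2. Ring-closing diene metathesis of its two 1,1-disubstituted alkenes with a catalyst built for tetrasubstituted alkenes, RuCl2(=CH-2-(i-PrO)C6H4)(1,3-di-o-tolylimidazolidin-2-ylidene), in toluene at 80 °C then gives 15.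

Step 17, macrocyclic ring-closing metathesis. Both reacting vinyl groups are conjugated and sluggish, so dimerisation may compete. The fallback closes the large ring first, through an irreversible ene–yne step; it sets out from 14 and comes back at 19. Treating 14 with i-Bu2AlH (CH2Cl2, −78 °C) gives (3S,4E,8S,9S,12E)-3-[(2-{[tert-butyl(dimethyl)silyl]oxymethyl}prop-2-en-1-yl)oxy]-8,9-epoxy-5,9,13-trimethyltetradeca-4,12-dien-1-yn-14-ol F3. Dess–Martin periodinane with NaHCO3 gives (2E,6S,7S,10E,12S)-12-[(2-{[tert-butyl(dimethyl)silyl]oxymethyl}prop-2-en-1-yl)oxy]-6,7-epoxy-2,6,10-trimethyltetradeca-2,10-dien-13-ynal F4. Ph3PCH3Br with KN(SiMe3)2 gives (3S,4E,8S,9S,12E)-3-[(2-{[tert-butyl(dimethyl)silyl]oxymethyl}prop-2-en-1-yl)oxy]-8,9-epoxy-5,9,13-trimethylpentadeca-4,12,14-trien-1-yne F5. RuCl2(=CHPh)(PCy3)(1,3-dimesitylimidazolidin-2-ylidene) at 1 mM in CH2Cl2 then runs an ene–yne–ene cascade: the carbene formed at the chain vinyl group closes the 14-membered ring onto the alkyne, and the new vinyl carbene closes the dihydrofuran, which gives 19 directly.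

**Further compounds**
F1 | step 8 | (3S,4E,8S,9S,12E)-8,9-epoxy-3-hydroxy-5,9,13-trimethyl-1-(trimethylsilyl)tetradeca-4,12-dien-1-yn-14-yl pivalate | CC(C)(C)C(=O)OC/C(C)=C/CC[C@]1(C)O[C@H]1CC/C(C)=C/[C@H](O)C#C[Si](C)(C)C
F2 | step 13 | (4S,5E,9S,10S,13E)-4-[(2-{[tert-butyl(dimethyl)silyl]oxymethyl}prop-2-en-1-yl)oxy]-9,10-epoxy-6,10,14-trimethyl-3-methylidenepentadeca-1,5,13-trien-15-yl pivalate | CC(C)(C)C(=O)OC/C(C)=C/CC[C@]1(C)O[C@H]1CC/C(C)=C/[C@H](OCC(=C)CO[Si](C)(C)C(C)(C)C)C(=C)C=C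
F3 | step 17 | (3S,4E,8S,9S,12E)-3-[(2-{[tert-butyl(dimethyl)silyl]oxymethyl}prop-2-en-1-yl)oxy]-8,9-epoxy-5,9,13-trimethyltetradeca-4,12-dien-1-yn-14-ol | OC/C(C)=C/CC[C@]1(C)O[C@H]1CC/C(C)=C/[C@H](OCC(=C)CO[Si](C)(C)C(C)(C)C)C#C
F4 | step 17 | (2E,6S,7S,10E,12S)-12-[(2-{[tert-butyl(dimethyl)silyl]oxymethyl}prop-2-en-1-yl)oxy]-6,7-epoxy-2,6,10-trimethyltetradeca-2,10-dien-13-ynal | O=C/C(C)=C/CC[C@]1(C)O[C@H]1CC/C(C)=C/[C@H](OCC(=C)CO[Si](C)(C)C(C)(C)C)C#C
F5 | step 17 | (3S,4E,8S,9S,12E)-3-[(2-{[tert-butyl(dimethyl)silyl]oxymethyl}prop-2-en-1-yl)oxy]-8,9-epoxy-5,9,13-trimethylpentadeca-4,12,14-trien-1-yne | C=C/C(C)=C/CC[C@]1(C)O[C@H]1CC/C(C)=C/[C@H](OCC(=C)CO[Si](C)(C)C(C)(C)C)C#C
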